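Slowness was what I saw first: after 10.0 min the target stood at 15.2%, averaged over the two runs, and c(reagent) of 0.48 M on Wednesday had not hurried it beyond Sunday's 0.27 M. The decision was whether to charge more reagent anyway.

| flask | substrate | reagent | free catalyst | added ligand | remark | time |
|---|---|---|---|---|---|---|
| Sunday's | 0.30 M | 0.27 M | 3 mM | 3.6 mM | run made earlier |  |
| Wednesday's | 0.30 M | 0.48 M | 3 mM | 3.6 mM | run made earlier |  |
| epsilon | 0.30 M | 0.390 M | 3.0 mM | 3.6 mM |  | 20 min |
| alpha | 0.30 M | 0.780 M | 3.0 mM | 3.6 mM |  | 20 min |

| run | time / min | target / % |
|---|---|---|
| Sunday's | 1.33 | 1.7 |
| Sunday's | 4.00 | 7.0 |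
| Sunday's | 6.00 | 10.8 |
| Sunday's | 10.0 | 15.4 |
| Wednesday's | 1.33 | 2.0 |
| Wednesday's | 4.00 | 6.6 |
| Wednesday's | 6.00 | 10.2 |
| Wednesday's | 10.0 | 15.0 |

(standard deviation of a reading: 0.5 percentage points)

1. which of the two there is more of at the end, epsilon (over-reaction product / target)
2. which of the two there is more of at the end, alpha (over-reaction product / target)
3. target at the end, in percent of the substrate charged, epsilon
4. target at the end, in percent of the substrate charged, alpha

More reagent showed no gain in speed, but the reagent might also consume the target. So I reckoned the target's lifetime against the reagent,: the time in which the reagent, held at its charge, would consume a given amount of target. Sunday's last reading exceeded Wednesday's by 0.4 percentage points, and two standard deviations of that difference stretch this to 1.8 points. Dividing by the extra reagent and by the target's accumulated time (half the average reading times the time) gave, at that edge of the scatter, 11.3 min for alpha and 22.6 min for epsilon.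

With target made at a steady pace and reagent held at its charge, target and over-reaction product stand equal at 1.59 lifetimes, however fast the making. So alpha could cross at 18.0 min, earlier than the end, while epsilon's crossing, at 35.9 min, came later than the end. My floors for the target were 20.2% in epsilon and 14.2% in alpha. I chose epsilon's charge.

The forecast gave 27% for epsilon and 26% for alpha, with the target ahead in both, saying of over-reaction that “it should remain minor at 20 min”.

Epsilon gave 23.4% of target against 12.0% of over-reaction product, and alpha gave 15.2% of target against 20.3%. Substrate stood at 64.1% in epsilon and 63.9% in alpha. Counted in my lifetimes, alpha's end lay at 1.77, past the crossing, and epsilon's at 0.887, short of it.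

    reagent + free catalyst → catalyst intermediate A (k = 1200 M⁻¹ min⁻¹)
    substrate + catalyst intermediate A → catalyst intermediate B (k = 21.0 M⁻¹ min⁻¹)
    catalyst intermediate B → catalyst intermediate C (k = 5.40 min⁻¹)
    catalyst intermediate C → free catalyst + target (k = 5.70 min⁻¹)
    reagent + target → over-reaction product (k = 0.150 M⁻¹ min⁻¹)
    free catalyst + added ligand ⇌ idle complex (K = 160 M⁻¹, k = 18.0 M⁻¹ min⁻¹)

A neighbour of alpha, charged with 0.012 M of free catalyst, has the same reagent, and no catalyst enters the lifetime, so the count again puts its end past the crossing. It gave 44.0% of target against 50.0% of over-reaction product.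

The earlier runs and the new flask were generated by integration for substances that don't exist.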